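The benzene ring is built last, around the ketone, so no phenol is acylated or unmasked beside the polyene. In the six-membered aromatic ring, the acyl-bearing carbon C1' has hydroxyl groups at C2' (ortho) and C4' (para). This 1,2,4-relationship is the regiochemical signature of a [4+2] union between a 1,1,3-trioxygenated butadiene and an ethynyl ketone. One Diels–Alder/aromatisation operation forms C1'–C2' and C5'–C6', closes the ring and frees both phenols. Its precursor is a terminal ynone that already holds the whole sesquiterpenoid chain and the (R)-quaternary carbon (methyl, vinyl, homogeranyl, CH2C=O). That centre is set early by copper-catalysed enantioselective SN2' alkynylation of farnesyl diethyl phosphate.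

Key step: step 9

Remark on configuration: the quaternary carbon of the target is R (vinyl > CH2C=O > CH2CH2 > CH3). The same spatial arrangement is called S in the two alkynyl intermediates only because ethynyl outranks vinyl.

Assumption: the antipode of the chiral imidazolinium salt that gives the S-configured enyne is fixed in a first small run; both antipodes derive from commercial (R,R)- or (S,S)-1,2-diphenylethane-1,2-diamine. Isomerically pure (2E,6E)-farnesol is used because the 2Z isomer would deliver the mirror-image centre.

Step 1
Reactants: 1 (2E,6E)-farnesol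
Product: 2 (2E,6E)-farnesyl diethyl phosphate
Conditions: ClP(O)(OEt)2, Et3N, DMAP (cat.), CH2Cl2, 0 °C → rt
Reagents that add atoms: diethyl chlorophosphate, CCOP(=O)(Cl)OCC
Why: DMAP-catalysed O-phosphorylation of a primary allylic alcohol leaves the C–O bond intact, so the 2E geometry that later decides the facial outcome is preserved.

Step 2
Reactants: 2 (2E,6E)-farnesyl diethyl phosphate; 3 trimethylsilylacetylene
Product: 5 (3S,6E)-3-ethenyl-3,7,11-trimethyl-1-(trimethylsilyl)dodeca-6,10-dien-1-yne, via alkynylalane 4 (not isolated)
Conditions: 3, i-Bu2AlH, Et3N (5 mol %), hexanes, rt; then 2, CuCl2·2H2O (5 mol %), enantiopure 2-(3-mesityl-4,5-diphenyl-4,5-dihydroimidazol-3-ium-1-yl)benzenesulfonate (5.5 mol %), THF, −15 °C → rt; aqueous quench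
Reagents that add atoms: diisobutylaluminium hydride, CC(C)C[AlH]CC(C)C (its i-Bu2Al unit appears only in 4)
Why: Amine-promoted metalation of 3 (loss of H2 rather than hydroalumination) gives 4, whose alkynyl group passes to the sulfonate-bridged NHC–copper centre and is delivered to C3 of the phosphate in a copper-catalysed enantioselective allylic substitution (SN2'), the chiral carbene choosing one face of the E-trisubstituted alkene and so setting the quaternary centre as S.

Step 3
Reactants: 5 (3S,6E)-3-ethenyl-3,7,11-trimethyl-1-(trimethylsilyl)dodeca-6,10-dien-1-yne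
Product: 6 (3S,6E)-3-ethenyl-3,7,11-trimethyldodeca-6,10-dien-1-yne
Conditions: K2CO3 (0.2 equiv), MeOH, rt
Reagents that add atoms: none
Why: Base-catalysed methanolysis of the C(sp)–Si bond (protodesilylation) is specific for the alkynylsilane and cannot affect a quaternary centre that has no acidic hydrogen.

Step 4
Reactants: 6 (3S,6E)-3-ethenyl-3,7,11-trimethyldodeca-6,10-dien-1-yne
Product: 7 (3R,6E)-3-ethenyl-3,7,11-trimethyldodeca-6,10-dienal
Conditions: [CpRu(NCMe){2-(Ph2P)-6-(t-Bu)C5H3N}2]PF6 (5 mol %), H2O (5 equiv), acetone, 70 °C
Reagents that add atoms: water, O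
Why: Ruthenium-catalysed anti-Markovnikov hydration runs through a metal vinylidene that only a terminal alkyne can form, so water ends up on the terminal carbon under neutral conditions while the vinyl group and both trisubstituted alkenes stay untouched.

Step 5
Reactants: 7 (3R,6E)-3-ethenyl-3,7,11-trimethyldodeca-6,10-dienal; 8 ethynylmagnesium bromide
Product: 9 (5R,8E)-5-ethenyl-5,9,13-trimethyltetradeca-8,12-dien-1-yn-3-ol (both C3 epimers)
Conditions: HC≡CMgBr (0.5 M in THF), THF, −78 → 0 °C; aqueous quench
Reagents that add atoms: none
Why: Grignard 1,2-addition of an alkynyl nucleophile to an accessible aldehyde carbonyl is reliable, and the carbinol centre, formed without control, is erased in step 6.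

Step 6
Reactants: 9 (5R,8E)-5-ethenyl-5,9,13-trimethyltetradeca-8,12-dien-1-yn-3-ol
Product: 10 (5R,8E)-5-ethenyl-5,9,13-trimethyltetradeca-8,12-dien-1-yn-3-one
Conditions: Dess–Martin periodinane, CH2Cl2, 0 °C → rt; pentane, filtration through a short silica pad; used at once
Reagents that add atoms: none
Why: Dess–Martin oxidation of the secondary propargylic alcohol is mild enough for the alkenes and the terminal alkyne, and the non-aqueous filtration keeps nucleophiles away from the new Michael acceptor.

Step 7
Reactants: 11 methyl acetoacetate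
Product: 12 methyl 3-(trimethylsilyloxy)but-2-enoate (E/Z mixture; the geometry is lost in step 8)
Conditions: Me3SiCl, Et3N, hexane, rt
Reagents that add atoms: chlorotrimethylsilane, C[Si](C)(C)Cl
Why: Soft enolisation of the β-keto ester by the amine and O-silylation of the ketone enol give the silyl enol ether, which is purified by filtration and distillation.

Step 8
Reactants: 12 methyl 3-(trimethylsilyloxy)but-2-enoate
Product: 14 (1Z)-1-methoxy-1,3-bis(trimethylsilyloxy)buta-1,3-diene, via lithium dienolate 13 (not isolated)
Conditions: LiN(i-Pr)2, THF, −78 °C; then Me3SiCl, −78 °C → rt; hexane, filtration under Ar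
Reagents that add atoms: chlorotrimethylsilane, C[Si](C)(C)Cl; lithium diisopropylamide, [Li]N(C(C)C)C(C)C (its lithium appears only in 13)
Why: Kinetic γ-deprotonation of the vinylogous ester gives cross-conjugated dienolate 13, which the hard silicon electrophile traps on oxygen (silyl ketene acetal formation); the C1=C2 geometry is of no consequence because C1 becomes a ring carbon.

Step 9
Reactants: 10 (5R,8E)-5-ethenyl-5,9,13-trimethyltetradeca-8,12-dien-1-yn-3-one; 14 (1Z)-1-methoxy-1,3-bis(trimethylsilyloxy)buta-1,3-diene
Product: 16 (3R,6E)-1-(2,4-dihydroxyphenyl)-3-ethenyl-3,7,11-trimethyldodeca-6,10-dien-1-one (CNP0157533.1), via cycloadduct 15 (not isolated)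
Conditions: 14 (2 equiv), toluene, Ar, 0 → 40 °C; then 0.1 M aq. HCl, THF, 0 °C
Reagents that add atoms: none
Why: This is a normal-electron-demand Diels–Alder reaction of a 1,1,3-trioxygenated butadiene with an acetylenic ketone followed by aromatisation, a known entry to resorcinols; the unsubstituted C4 of 14 (largest HOMO coefficient) engages the unsubstituted alkyne carbon C1 of 10 (largest LUMO coefficient) in a single kinetic step whose two bonds form far out of step, the transition state resembling a conjugate addition, and the ketene-acetal carbon C1 of 14 closes onto C2 of 10. The one new ring, the six-membered carbocycle of 15, is thus closed by an intermolecular [4+2] cycloaddition that makes two C–C bonds in one event. On brief contact with dilute acid both O–Si bonds hydrolyse, the hydroxyl freed at the ketal carbon pushes out methanol, and enolisation gives the arene, pulled by aromaticity and by the hydrogen bond from the ortho hydroxyl to the ketone. No lasting stereocentre is made, since the ketal carbon of 15 forms as a mixture and ends up sp2, while the quaternary carbon, insulated by a CH2 group and lacking any acidic hydrogen, keeps its R configuration. The step needs regioselectivity, which the matched donor–acceptor polarisation of the partners secures (oxygen ortho and para to the acyl carbon), and chemoselectivity, which follows because the isolated alkenes of the side chain carry no electron-withdrawing group and are inert to an electron-rich diene.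

Compound list
1 | (2E,6E)-farnesol | CC(C)=CCC/C(C)=C/CC/C(C)=C/CO | starting material
2 | (2E,6E)-farnesyl diethyl phosphate | CC(C)=CCC/C(C)=C/CC/C(C)=C/COP(=O)(OCC)OCC | intermediate
3 | trimethylsilylacetylene | C#C[Si](C)(C)C | starting material
4 | diisobutyl[(trimethylsilyl)ethynyl]aluminium | CC(C)C[Al](CC(C)C)C#C[Si](C)(C)C | intermediate
5 | (3S,6E)-3-ethenyl-3,7,11-trimethyl-1-(trimethylsilyl)dodeca-6,10-dien-1-yne | C=C[C@](C)(CC/C=C(\C)CCC=C(C)C)C#C[Si](C)(C)C | intermediate
6 | (3S,6E)-3-ethenyl-3,7,11-trimethyldodeca-6,10-dien-1-yne | C=C[C@](C)(CC/C=C(\C)CCC=C(C)C)C#C | intermediate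
7 | (3R,6E)-3-ethenyl-3,7,11-trimethyldodeca-6,10-dienal | C=C[C@](C)(CC/C=C(\C)CCC=C(C)C)CC=O | intermediate
8 | ethynylmagnesium bromide | C#C[Mg]Br | starting material
9 | (5R,8E)-5-ethenyl-5,9,13-trimethyltetradeca-8,12-dien-1-yn-3-ol, both C3 epimers | C=C[C@](C)(CC/C=C(\C)CCC=C(C)C)CC(O)C#C | intermediate
10 | (5R,8E)-5-ethenyl-5,9,13-trimethyltetradeca-8,12-dien-1-yn-3-one | C=C[C@](C)(CC/C=C(\C)CCC=C(C)C)CC(=O)C#C | intermediate
11 | methyl acetoacetate | COC(=O)CC(C)=O | starting material
12 | methyl 3-(trimethylsilyloxy)but-2-enoate, E/Z mixture | COC(=O)C=C(C)O[Si](C)(C)C | intermediate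
13 | lithium 1-methoxy-3-(trimethylsilyloxy)buta-1,3-dien-1-olate | CO/C([O-])=C/C(=C)O[Si](C)(C)C.[Li+] | intermediate
14 | (1Z)-1-methoxy-1,3-bis(trimethylsilyloxy)buta-1,3-diene | CO/C(O[Si](C)(C)C)=C/C(=C)O[Si](C)(C)C | intermediate
15 | (3R,6E)-3-ethenyl-1-[6-methoxy-4,6-bis(trimethylsilyloxy)cyclohexa-1,4-dien-1-yl]-3,7,11-trimethyldodeca-6,10-dien-1-one, both ketal epimers | C=C[C@](C)(CC/C=C(\C)CCC=C(C)C)CC(=O)C1=CCC(O[Si](C)(C)C)=CC1(OC)O[Si](C)(C)C | intermediate
16 | (3R,6E)-1-(2,4-dihydroxyphenyl)-3-ethenyl-3,7,11-trimethyldodeca-6,10-dien-1-one (CNP0157533.1) | C=C[C@](C)(CC/C=C(\C)CCC=C(C)C)CC(=O)c1ccc(O)cc1O | target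

Total step count: 9. Longest linear sequence: 7 (steps 1–6 and 9).

Steps most likely to fail

**Step 9.**
- What may go wrong: the nucleophilic ketene acetal may trigger oligomerisation of the terminal ynone. Moisture may protodesilylate the diene before it reacts. Aromatisation may proceed by loss of silanol instead of methanol, which would leave the ortho oxygen methylated.
- Fallback: it sets out from 7 and comes back at 16, and it brings the arene in ready-made as an aryl-metal. Commercial 4-bromoresorcinol is protected (chloromethyl methyl ether, i-Pr2NEt, CH2Cl2) as 1-bromo-2,4-bis(methoxymethoxy)benzene F1. Bromine–lithium exchange (n-BuLi, THF, −78 °C) gives 2,4-bis(methoxymethoxy)phenyllithium F2. This adds to aldehyde 7 and, after an aqueous quench, gives (3R,6E)-1-[2,4-bis(methoxymethoxy)phenyl]-3-ethenyl-3,7,11-trimethyldodeca-6,10-dien-1-ol F3 as both carbinol epimers. Oxidation of the benzylic alcohol (MnO2, CH2Cl2) gives (3R,6E)-1-[2,4-bis(methoxymethoxy)phenyl]-3-ethenyl-3,7,11-trimethyldodeca-6,10-dien-1-one F4. Acetal exchange (cat. p-TsOH, MeOH, rt to 40 °C) then frees 16.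
- Cost: this path replaces steps 5–9 and accepts a short contact of the polyene with mild acid.

**Step 2.**
- What may go wrong: facial discrimination may be weak because the two substituents on the reacting alkene carbon (methyl and a primary alkyl chain) differ little in size. Direct SN2 displacement, or transfer of isobutyl or hydride from aluminium, may also compete.
- Fallback: it sets out from 1 and comes back at 5, and it relies on reagent-controlled epoxidation followed by stereospecific substitution. Sharpless asymmetric epoxidation of 1 (Ti(Oi-Pr)4, D-(−)-diethyl tartrate, t-BuOOH, 4 Å sieves, CH2Cl2, −20 °C) touches only the allylic-alcohol alkene and should give (2R,3R)-2,3-epoxyfarnesol F5. Alkynylalane 4 (3 equiv, made as in step 2, toluene, 0 °C) opens the aluminium-bound epoxy alcohol at the tertiary carbon C3 with inversion. This is the known organoalane route from 2,3-epoxy alcohols to 1,2-diols, and it gives (2S,3R,6E)-3,7,11-trimethyl-3-[(trimethylsilyl)ethynyl]dodeca-6,10-diene-1,2-diol F6. Reductive 1,2-elimination of the diol (PPh3, I2, imidazole, toluene, 80 °C) turns C1–C2 into the vinyl group and gives 5.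

**Step 4.**
- What may go wrong: the vinylidene may form or hydrate slowly next to the fully substituted carbon, so that conversion stalls while the catalyst decays.
- Fallback: it sets out from 6 and comes back at 7 by hydroboration–oxidation. Cp2Zr(H)Cl-catalysed syn addition of pinacolborane (Et3N cat., CH2Cl2, rt to 50 °C) places boron on the terminal alkyne carbon, ahead of the slower neopentyl-type vinyl group. The product is 2-[(1E,3S,6E)-3-ethenyl-3,7,11-trimethyldodeca-1,6,10-trien-1-yl]-4,4,5,5-tetramethyl-1,3,2-dioxaborolane F7. NaBO3·4H2O (THF/H2O, rt) oxidises the C–B bond, and the enol tautomerises to 7.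

Further compounds
F1 | step 9 | 1-bromo-2,4-bis(methoxymethoxy)benzene | COCOc1ccc(Br)c(OCOC)c1
F2 | step 9 | 2,4-bis(methoxymethoxy)phenyllithium | [Li]c1ccc(OCOC)cc1OCOC
F3 | step 9 | (3R,6E)-1-[2,4-bis(methoxymethoxy)phenyl]-3-ethenyl-3,7,11-trimethyldodeca-6,10-dien-1-ol | C=C[C@](C)(CC/C=C(\C)CCC=C(C)C)CC(O)c1ccc(OCOC)cc1OCOC
F4 | step 9 | (3R,6E)-1-[2,4-bis(methoxymethoxy)phenyl]-3-ethenyl-3,7,11-trimethyldodeca-6,10-dien-1-one | C=C[C@](C)(CC/C=C(\C)CCC=C(C)C)CC(=O)c1ccc(OCOC)cc1OCOC
F5 | step 2 | (2R,3R)-2,3-epoxyfarnesol | OC[C@H]1O[C@]1(C)CC/C=C(\C)CCC=C(C)C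
F6 | step 2 | (2S,3R,6E)-3,7,11-trimethyl-3-[(trimethylsilyl)ethynyl]dodeca-6,10-diene-1,2-diol | OC[C@@H](O)[C@](C)(CC/C=C(\C)CCC=C(C)C)C#C[Si](C)(C)C
F7 | step 4 | 2-[(1E,3S,6E)-3-ethenyl-3,7,11-trimethyldodeca-1,6,10-trien-1-yl]-4,4,5,5-tetramethyl-1,3,2-dioxaborolane | C=C[C@](C)(CC/C=C(\C)CCC=C(C)C)/C=C/B1OC(C)(C)C(C)(C)O1
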